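**Retrosynthetic overview**

- The target comes from its 15-deoxy congener by a last allylic C–H hydroxylation of the C4 methyl group, the order nature also uses.
- The 15-deoxy germacranolide comes from one open-chain C15 bromo enal that already carries the 8-methacrylate and the 9-acetate. A chromium-mediated intramolecular allylation forms C6–C7 (the bond made by germacrene A synthase) and so closes the 10-membered ring first; the C6 alkoxide then closes the γ-lactone on C12 in the same flask. C6 and C7 are set from C8 alone.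
- The bromo enal comes from a Morita–Baylis–Hillman adduct of a C8–C9 epoxy aldehyde (C7–C11 bond); acetolysis of the epoxide at C9 with inversion tells the two ester oxygens apart.
- The epoxy aldehyde comes from organocatalytic epoxidation of a dienal, made by Suzuki coupling (C9–C10) of a (Z)-α-iodoenoate (iodo-Wittig, C1=C10).
- C1–C6 and C15 come from neryl acetate by selective ozonolysis; its acetate is the only protecting group.

Assumption: atom labels follow germacrane numbering (C1–C10 ring, C11–C13 lactone unit, C14 ester carbon, C15 on C4), and the (R)-diarylprolinol silyl ether is taken to give the (2R,3S)-epoxy aldehyde, as it does with cinnamaldehyde.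

**Route**

Step 1
Reactants: 1 neryl acetate [(2Z)-3,7-dimethylocta-2,6-dien-1-yl acetate]
Product: 2 (2Z)-3-methyl-6-oxohex-2-en-1-yl acetate
Conditions: O3 (1.0 equiv, Sudan Red 7B end point), CH2Cl2, −78 °C; then Me2S, −78 °C → rt
Reagents that add atoms: ozone ([O-][O+]=O)
Why: Chemoselective ozonolysis (Criegee mechanism): the distal trisubstituted alkene reacts much faster than the 2,3-alkene, which is deactivated by the allylic acetate, and the Z geometry is untouched.

Step 2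
Reactants: 2 (2Z)-3-methyl-6-oxohex-2-en-1-yl acetate; 3 methyl (triphenyl-λ5-phosphanylidene)acetate
Product: 5 methyl (2Z,6Z)-8-(acetyloxy)-2-iodo-6-methylocta-2,6-dienoate, via iodo ylide 4 (not isolated)
Conditions: 3, NIS, CH2Cl2, −20 °C, 30 min; then 2, −20 °C → rt
Reagents that add atoms: N-iodosuccinimide (O=C1CCC(=O)N1I)
Why: Iodination of the stabilised ylide followed by Wittig olefination of the aliphatic aldehyde places iodine cis to the chain (Z), which fixes the later C1=C10 geometry (C2 cis to C9).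

Step 3
Reactants: 5 methyl (2Z,6Z)-8-(acetyloxy)-2-iodo-6-methylocta-2,6-dienoate; 6 2-[(1E)-3,3-diethoxyprop-1-en-1-yl]-4,4,5,5-tetramethyl-1,3,2-dioxaborolane
Product: 9 methyl (2E,6Z)-8-hydroxy-6-methyl-2-[(1E)-3-oxoprop-1-en-1-yl]octa-2,6-dienoate, via acetate acetal 7 (not isolated), via hydroxy acetal 8 (not isolated)
Conditions: PdCl2(dppf) (5 mol %), K3PO4 (3 equiv), THF/H2O, 45 °C; then MeOH, K2CO3 (0.2 equiv), rt; then 1 M HCl to pH 3, 0 °C
Reagents that add atoms: water (O)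
Why: Suzuki–Miyaura coupling forms C9–C10 with retention at both alkenes, the basic methanol then removes the primary acetate by transesterification, and dilute acid hydrolyses the vinylogous acetal to the (E)-enal.

Step 4
Reactants: 9 methyl (2E,6Z)-8-hydroxy-6-methyl-2-[(1E)-3-oxoprop-1-en-1-yl]octa-2,6-dienoate
Product: 10 methyl (2E,6Z)-2-[(2S,3R)-3-formyloxiran-2-yl]-8-hydroxy-6-methylocta-2,6-dienoate
Conditions: (R)-2-{bis[3,5-bis(trifluoromethyl)phenyl][(trimethylsilyl)oxy]methyl}pyrrolidine (10 mol %), 35% aq. H2O2 (1.3 equiv), CH2Cl2, rt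
Reagents that add atoms: hydrogen peroxide (OO)
Why: Jørgensen–Hayashi iminium/enamine epoxidation: only the enal is activated and the catalyst shields one face, giving the trans epoxide with C8 (R) and C9 (S), the two centres from which C8 and C9 of the target derive.

Step 5
Reactants: 10 methyl (2E,6Z)-2-[(2S,3R)-3-formyloxiran-2-yl]-8-hydroxy-6-methylocta-2,6-dienoate; 11 methyl acrylate
Product: 12 methyl (2E,6Z)-8-hydroxy-2-{(2S,3S)-3-[1-hydroxy-2-(methoxycarbonyl)prop-2-en-1-yl]oxiran-2-yl}-6-methylocta-2,6-dienoate (both carbinol epimers)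
Conditions: 11 (5 equiv), DABCO (0.5 equiv), DMSO, rt, 24–48 h
Reagents that add atoms: none
Why: Morita–Baylis–Hillman reaction on an activated α-oxygenated aldehyde forms C7–C11; the new C7 carbinol is formed unselectively and is erased in step 9.

Step 6
Reactants: 12 methyl (2E,6Z)-8-hydroxy-2-{(2S,3S)-3-[1-hydroxy-2-(methoxycarbonyl)prop-2-en-1-yl]oxiran-2-yl}-6-methylocta-2,6-dienoate
Product: 13 methyl (2E,6Z)-2-[(1R,2S)-1-(acetyloxy)-2,3-dihydroxy-4-(methoxycarbonyl)pent-4-en-1-yl]-8-hydroxy-6-methylocta-2,6-dienoate (both C7 epimers)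
Conditions: Ti(OiPr)4 (1.5 equiv), AcOH (3 equiv), CH2Cl2, 0 °C → rt
Reagents that add atoms: acetic acid (CC(=O)O)
Why: Sharpless titanium-mediated opening of a 2,3-epoxy alcohol: the C7 alkoxide–titanium chelate directs acetate to the distal, allylic epoxide carbon (C9) with inversion, giving C9 (R) with its acetate in place and leaving C8 (S) as a free hydroxyl (anti diol pattern).

Step 7
Reactants: 13 methyl (2E,6Z)-2-[(1R,2S)-1-(acetyloxy)-2,3-dihydroxy-4-(methoxycarbonyl)pent-4-en-1-yl]-8-hydroxy-6-methylocta-2,6-dienoate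
Product: 14 methyl (2E,6Z)-2-[(1R,2S)-1-(acetyloxy)-2,3-dihydroxy-4-(methoxycarbonyl)pent-4-en-1-yl]-6-methyl-8-oxoocta-2,6-dienoate
Conditions: Cu(MeCN)4OTf (5 mol %), 2,2′-bipyridine (5 mol %), TEMPO (5 mol %), N-methylimidazole (10 mol %), air, MeCN, rt
Reagents that add atoms: none
Why: Stahl copper/TEMPO aerobic oxidation is selective for the primary allylic alcohol over the two secondary alcohols and gives the (Z)-enal without isomerisation.

Step 8
Reactants: 14 methyl (2E,6Z)-2-[(1R,2S)-1-(acetyloxy)-2,3-dihydroxy-4-(methoxycarbonyl)pent-4-en-1-yl]-6-methyl-8-oxoocta-2,6-dienoate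
Product: 15 methyl (2E,6Z)-2-[(1R,2S)-1-(acetyloxy)-4-(methoxycarbonyl)-2,3-bis[(2-methylprop-2-enoyl)oxy]pent-4-en-1-yl]-6-methyl-8-oxoocta-2,6-dienoate (both C7 epimers)
Conditions: methacrylic anhydride (3 equiv), Et3N (4 equiv), DMAP (10 mol %), CH2Cl2, −20 → 0 °C
Reagents that add atoms: methacrylic anhydride (CC(=C)C(=O)OC(=O)C(C)=C)
Why: DMAP-catalysed acylation esterifies both secondary hydroxyls quickly at low temperature (ahead of acetyl migration), installing the C8 methacrylate of the target and turning the C7 oxygen into a leaving group.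

Step 9
Reactants: 15 methyl (2E,6Z)-2-[(1R,2S)-1-(acetyloxy)-4-(methoxycarbonyl)-2,3-bis[(2-methylprop-2-enoyl)oxy]pent-4-en-1-yl]-6-methyl-8-oxoocta-2,6-dienoate
Product: 16 methyl (2E,6Z)-2-[(1R,2S,3Z)-1-(acetyloxy)-5-bromo-4-(methoxycarbonyl)-2-[(2-methylprop-2-enoyl)oxy]pent-3-en-1-yl]-6-methyl-8-oxoocta-2,6-dienoate
Conditions: MgBr2·OEt2 (1.5 equiv), THF, 0 °C → rt
Reagents that add atoms: magnesium dibromide diethyl etherate ([Mg+2].[Br-].[Br-])
Why: Lewis acid-assisted SN2′ displacement of the Morita–Baylis–Hillman ester by bromide at the unhindered terminal methylene gives the thermodynamic (Z)-2-(bromomethyl)enoate and removes the C7 stereocentre; the other two allylic esters would need attack at a substituted carbon and stay.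

Step 10
Reactants: 16 methyl (2E,6Z)-2-[(1R,2S,3Z)-1-(acetyloxy)-5-bromo-4-(methoxycarbonyl)-2-[(2-methylprop-2-enoyl)oxy]pent-3-en-1-yl]-6-methyl-8-oxoocta-2,6-dienoate
Product: 18 methyl (3aS,4S,5R,6E,10Z,11aR)-5-(acetyloxy)-10-methyl-3-methylidene-4-[(2-methylprop-2-enoyl)oxy]-2-oxo-2,3,3a,4,5,8,9,11a-octahydrocyclodeca[b]furan-6-carboxylate (15-deoxy target), via hydroxy ester 17 (not isolated)
Conditions: CrCl2 (8 equiv), THF/DMF (4:1), 2 mM, addition of 16 over 10 h, rt; then aq. NH4Cl; CSA (cat.), CH2Cl2, rt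
Reagents that add atoms: none
Why: Intramolecular Nozaki–Hiyama–Kishi (Barbier-type) allylation–lactonisation: the 2-(methoxycarbonyl)allylchromium adds through C7 to the C6 aldehyde in a chair Zimmerman–Traxler transition state with both chain ends equatorial (anti adduct, hence the trans lactone, C6 R), on the allyl face anti to C9 with H8 eclipsing the alkene (A(1,3) strain, C7 S), and the trivalent chromium C6 alkoxide then closes the lactone on the C12 methyl ester.

Step 11
Reactants: 18 methyl (3aS,4S,5R,6E,10Z,11aR)-5-(acetyloxy)-10-methyl-3-methylidene-4-[(2-methylprop-2-enoyl)oxy]-2-oxo-2,3,3a,4,5,8,9,11a-octahydrocyclodeca[b]furan-6-carboxylate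
Product: 19 methyl (3aS,4S,5R,6E,10E,11aR)-5-(acetyloxy)-10-(hydroxymethyl)-3-methylidene-4-[(2-methylprop-2-enoyl)oxy]-2-oxo-2,3,3a,4,5,8,9,11a-octahydrocyclodeca[b]furan-6-carboxylate (target, CNP0179134.4)
Conditions: SeO2 (0.5 equiv), t-BuOOH (3 equiv, in decane), CH2Cl2, 0 °C → rt
Reagents that add atoms: tert-butyl hydroperoxide (CC(C)(C)OO); selenium dioxide (O=[Se]=O)
Why: Riley/Sharpless allylic oxidation (ene reaction, then [2,3]-sigmatropic shift) acts on the only electron-rich alkene at its (E)-methyl group, as in parthenolide → melampomagnolide B, and the [2,3] shift returns the C4=C5 bond with the hydroxymethyl trans to C6.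

**Compound list**

1 | neryl acetate, (2Z)-3,7-dimethylocta-2,6-dien-1-yl acetate | CC(C)=CCC/C(C)=C\COC(C)=O | starting material
2 | (2Z)-3-methyl-6-oxohex-2-en-1-yl acetate | O=CCC/C(C)=C\COC(C)=O | intermediate
3 | methyl (triphenyl-λ5-phosphanylidene)acetate | COC(=O)C=P(c1ccccc1)(c1ccccc1)c1ccccc1 | starting material
4 | methyl iodo(triphenyl-λ5-phosphanylidene)acetate (iodo ylide, not isolated) | COC(=O)C(I)=P(c1ccccc1)(c1ccccc1)c1ccccc1 | intermediate
5 | methyl (2Z,6Z)-8-(acetyloxy)-2-iodo-6-methylocta-2,6-dienoate | COC(=O)/C(I)=C/CC/C(C)=C\COC(C)=O | intermediate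
6 | 2-[(1E)-3,3-diethoxyprop-1-en-1-yl]-4,4,5,5-tetramethyl-1,3,2-dioxaborolane | CCOC(OCC)/C=C/B1OC(C)(C)C(C)(C)O1 | starting material
7 | methyl (2E,6Z)-8-(acetyloxy)-2-[(1E)-3,3-diethoxyprop-1-en-1-yl]-6-methylocta-2,6-dienoate (not isolated) | COC(=O)/C(=C/CC/C(C)=C\COC(C)=O)/C=C/C(OCC)OCC | intermediate
8 | methyl (2E,6Z)-2-[(1E)-3,3-diethoxyprop-1-en-1-yl]-8-hydroxy-6-methylocta-2,6-dienoate (not isolated) | COC(=O)/C(=C/CC/C(C)=C\CO)/C=C/C(OCC)OCC | intermediate
9 | methyl (2E,6Z)-8-hydroxy-6-methyl-2-[(1E)-3-oxoprop-1-en-1-yl]octa-2,6-dienoate | COC(=O)/C(=C/CC/C(C)=C\CO)/C=C/C=O | intermediate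
10 | methyl (2E,6Z)-2-[(2S,3R)-3-formyloxiran-2-yl]-8-hydroxy-6-methylocta-2,6-dienoate | COC(=O)/C(=C/CC/C(C)=C\CO)[C@@H]1O[C@H]1C=O | intermediate
11 | methyl acrylate | C=CC(=O)OC | starting material
12 | methyl (2E,6Z)-8-hydroxy-2-{(2S,3S)-3-[1-hydroxy-2-(methoxycarbonyl)prop-2-en-1-yl]oxiran-2-yl}-6-methylocta-2,6-dienoate (both carbinol epimers) | COC(=O)/C(=C/CC/C(C)=C\CO)[C@@H]1O[C@H]1C(O)C(=C)C(=O)OC | intermediate
13 | methyl (2E,6Z)-2-[(1R,2S)-1-(acetyloxy)-2,3-dihydroxy-4-(methoxycarbonyl)pent-4-en-1-yl]-8-hydroxy-6-methylocta-2,6-dienoate (both C7 epimers) | COC(=O)/C(=C/CC/C(C)=C\CO)[C@@H](OC(C)=O)[C@@H](O)C(O)C(=C)C(=O)OC | intermediate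
14 | methyl (2E,6Z)-2-[(1R,2S)-1-(acetyloxy)-2,3-dihydroxy-4-(methoxycarbonyl)pent-4-en-1-yl]-6-methyl-8-oxoocta-2,6-dienoate (both C7 epimers) | COC(=O)/C(=C/CC/C(C)=C\C=O)[C@@H](OC(C)=O)[C@@H](O)C(O)C(=C)C(=O)OC | intermediate
15 | methyl (2E,6Z)-2-[(1R,2S)-1-(acetyloxy)-4-(methoxycarbonyl)-2,3-bis[(2-methylprop-2-enoyl)oxy]pent-4-en-1-yl]-6-methyl-8-oxoocta-2,6-dienoate (both C7 epimers) | COC(=O)/C(=C/CC/C(C)=C\C=O)[C@@H](OC(C)=O)[C@@H](OC(=O)C(C)=C)C(OC(=O)C(C)=C)C(=C)C(=O)OC | intermediate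
16 | methyl (2E,6Z)-2-[(1R,2S,3Z)-1-(acetyloxy)-5-bromo-4-(methoxycarbonyl)-2-[(2-methylprop-2-enoyl)oxy]pent-3-en-1-yl]-6-methyl-8-oxoocta-2,6-dienoate | COC(=O)/C(=C/CC/C(C)=C\C=O)[C@@H](OC(C)=O)[C@@H](OC(=O)C(C)=C)/C=C(\CBr)C(=O)OC | intermediate
17 | methyl (1E,5Z,7R,8S,9S,10R)-10-(acetyloxy)-7-hydroxy-8-(3-methoxy-3-oxoprop-1-en-2-yl)-5-methyl-9-[(2-methylprop-2-enoyl)oxy]cyclodeca-1,5-diene-1-carboxylate (not isolated) | C=C(C)C(=O)O[C@H]1[C@@H](C(=C)C(=O)OC)[C@H](O)/C=C(/C)CC/C=C(/C(=O)OC)[C@H]1OC(C)=O | intermediate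
18 | methyl (3aS,4S,5R,6E,10Z,11aR)-5-(acetyloxy)-10-methyl-3-methylidene-4-[(2-methylprop-2-enoyl)oxy]-2-oxo-2,3,3a,4,5,8,9,11a-octahydrocyclodeca[b]furan-6-carboxylate | C=C(C)C(=O)O[C@H]1[C@H]2C(=C)C(=O)O[C@@H]2/C=C(/C)CC/C=C(/C(=O)OC)[C@H]1OC(C)=O | intermediate
19 | methyl (3aS,4S,5R,6E,10E,11aR)-5-(acetyloxy)-10-(hydroxymethyl)-3-methylidene-4-[(2-methylprop-2-enoyl)oxy]-2-oxo-2,3,3a,4,5,8,9,11a-octahydrocyclodeca[b]furan-6-carboxylate | C=C(C)C(=O)O[C@H]1[C@H]2C(=C)C(=O)O[C@@H]2/C=C(/CO)CC/C=C(/C(=O)OC)[C@H]1OC(C)=O | target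

**Step count and risks**

Total step count: 11. Longest linear sequence: 11 steps (1 → 19).

The three steps most likely to fail:

Step 10 (macrocyclisation). The allylchromium carries a carboxylate on the neighbouring carbon (possible elimination or acyl transfer), the ring closure competes with oligomerisation, and the C7 face selectivity rests on one stereocentre. The fallback closes the ring before O8 is acylated and sets out from 14. Corey–Kim bromination (NBS, Me2S, CH2Cl2, −20 °C) of the Morita–Baylis–Hillman hydroxyl gives the bromo alcohol methyl (2E,6Z)-2-[(1R,2S,3Z)-1-(acetyloxy)-5-bromo-2-hydroxy-4-(methoxycarbonyl)pent-3-en-1-yl]-6-methyl-8-oxoocta-2,6-dienoate F1. CrCl2 at the same high dilution then cyclises it with C8 as a chromium alkoxide, which cannot leave and can steer the aldehyde by chelation, giving the open hydroxy ester methyl (1E,5Z,7R,8S,9S,10R)-10-(acetyloxy)-7,9-dihydroxy-8-(3-methoxy-3-oxoprop-1-en-2-yl)-5-methylcyclodeca-1,5-diene-1-carboxylate F2 (not isolated) and from it the 8-hydroxy lactone methyl (3aR,4S,5R,6E,10Z,11aR)-5-(acetyloxy)-4-hydroxy-10-methyl-3-methylidene-2-oxo-2,3,3a,4,5,8,9,11a-octahydrocyclodeca[b]furan-6-carboxylate F3. Methacrylic anhydride, Et3N and DMAP acylate O8 and the route is rejoined at 18.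

Step 11 (C15 hydroxylation). The alkene is deactivated by the allylic lactone oxygen, C3 can compete, and alcohol/aldehyde mixtures are common. The fallback sets out from 18: stoichiometric SeO2 in wet 1,4-dioxane at 70 °C drives the oxidation through to the aldehyde methyl (3aS,4S,5R,6E,10E,11aR)-5-(acetyloxy)-10-formyl-3-methylidene-4-[(2-methylprop-2-enoyl)oxy]-2-oxo-2,3,3a,4,5,8,9,11a-octahydrocyclodeca[b]furan-6-carboxylate F4, which is reduced 1,2-selectively (NaBH4, CeCl3·7H2O, MeOH, −78 °C, Luche) to rejoin the route at 19.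

Step 5 (Morita–Baylis–Hillman on the epoxy aldehyde). DABCO may open or degrade the epoxy aldehyde, add to the free hydroxyl/acrylate pair, or the reaction may stall. The fallback sets out from 10 and replaces amine catalysis by a preformed nucleophile: hydroalumination of methyl propiolate (i-Bu2AlH, N-methylmorpholine N-oxide, THF, 0 °C) gives the vinylalane methyl 2-[bis(2-methylpropyl)alumanyl]prop-2-enoate F5. F5 adds to the aldehyde of 10 at −78 → 0 °C (vinylalumination; one extra equivalent is spent on the free hydroxyl) and the route is rejoined at 12.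

**Further compounds**

F1 | step 10 | methyl (2E,6Z)-2-[(1R,2S,3Z)-1-(acetyloxy)-5-bromo-2-hydroxy-4-(methoxycarbonyl)pent-3-en-1-yl]-6-methyl-8-oxoocta-2,6-dienoate | COC(=O)/C(=C/CC/C(C)=C\C=O)[C@@H](OC(C)=O)[C@@H](O)/C=C(\CBr)C(=O)OC
F2 | step 10 | methyl (1E,5Z,7R,8S,9S,10R)-10-(acetyloxy)-7,9-dihydroxy-8-(3-methoxy-3-oxoprop-1-en-2-yl)-5-methylcyclodeca-1,5-diene-1-carboxylate | O[C@H]1[C@@H](C(=C)C(=O)OC)[C@H](O)/C=C(/C)CC/C=C(/C(=O)OC)[C@H]1OC(C)=O
F3 | step 10 | methyl (3aR,4S,5R,6E,10Z,11aR)-5-(acetyloxy)-4-hydroxy-10-methyl-3-methylidene-2-oxo-2,3,3a,4,5,8,9,11a-octahydrocyclodeca[b]furan-6-carboxylate | O[C@H]1[C@H]2C(=C)C(=O)O[C@@H]2/C=C(/C)CC/C=C(/C(=O)OC)[C@H]1OC(C)=O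
F4 | step 11 | methyl (3aS,4S,5R,6E,10E,11aR)-5-(acetyloxy)-10-formyl-3-methylidene-4-[(2-methylprop-2-enoyl)oxy]-2-oxo-2,3,3a,4,5,8,9,11a-octahydrocyclodeca[b]furan-6-carboxylate | C=C(C)C(=O)O[C@H]1[C@H]2C(=C)C(=O)O[C@@H]2/C=C(/C=O)CC/C=C(/C(=O)OC)[C@H]1OC(C)=O
F5 | step 5 | methyl 2-[bis(2-methylpropyl)alumanyl]prop-2-enoate | COC(=O)C(=C)[Al](CC(C)C)CC(C)C
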